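A solution holding 14 mM of target and 43 mM of dissolved substrate was the picture I reckoned with in this flask, for as long as solid substrate lasted.

solid substrate 0.28 M; reagent 1.00 equiv; time 30 min

    solid product ⇌ target, rate k1*(cs1 - [target]) while solid is left; crystals form when [target] > cs1 (cs1 = 14 mM, k1 = 0.984 s⁻¹)
    solid substrate + target → side product (k2 = 0.107 M⁻¹ s⁻¹)
    solid substrate ⇌ dissolved substrate, rate k3*(cs3 - [dissolved substrate]) while solid is left; crystals form when [dissolved substrate] > cs3 (cs3 = 43 mM, k3 = 0.501 s⁻¹)
    reagent ⇌ dormant form (K4 = 0.351, k4 = 0.0152 s⁻¹)
    dissolved substrate + reagent → target (k5 = 0.0671 M⁻¹ s⁻¹)

- percent here means solid substrate units held: one side product counts as two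
- what is said of target includes solid product
- solid substrate, solid product is a solid; its amount is given per volume of the solution
- at the start none of the solid substrate is in solution
- dissolved substrate means what is dissolved; the solid is not counted in it
- run time (flask): 30 min

- zeta: doubling the solubility in step 1, all else as stated
- epsilon: doubling the dissolution coefficient of step 3, all else as stated
- theta: doubling the dissolution coefficient of step 1, all else as stated
- eta: doubling the solubility in step 3, all else as stated

- the target and solid product together standing at 30 min, as a percentage of the solid substrate charged
- concentration of dissolved substrate in solution at 15 min, in percent of saturation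
- the change that raises the amount of target and solid product together at 30 min, in percent of the solid substrate charged most ("none" if none brings more than 2 percentage points) (zeta / epsilon / theta / eta / none)
- amount of target and solid product together at 30 min, in percent of the solid substrate charged, after theta

The picture rested on times. Dissolved substrate refills with a half-life of 1.38 s, far shorter than the 0.61 min of its use. Target, once crystals stand, refills in 0.704 s against 0.39 min. Reagent and dormant form keep their ratio, relaxing in 0.197 min, far less than 30 min. I neglected the first rise of target.

So both steps become pseudo-first-order. Reagent, free and dormant together, falls with one constant, and the side step eats solid with another: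

pull = 0.128 min⁻¹, side = 0.0899 min⁻¹

Filling the solution leaves 0.237 M of solid to share out. Each side event costs two units.

My first way held reagent at its first level, so the solid lost a constant amount per minute through reagent, plus a side loss proportional to what solid remained:

time = ln((pull × charge + side × solid) / (pull × charge)) / side = 5.19 min, y = 63.6%

My second way let reagent fall exponentially and solved the solid's balance, with D = pull × charge / (pull − side) = 0.938 M:

window = ln(D / (D − solid)) / (pull − side) = 7.61 min

I call this the side window, the time from the start until the solid substrate reaches zero. At its end 0.106 M of reagent remains, more than the 43 mM still dissolved. Solid not spent through reagent went to 0.0625 M of side events, so the loss is 44.7% and y = 55.3%.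

The two ways part, the first standing higher. The first cheats: about a third of the reagent remains at the window's end, yet it held the charge. I committed to 55.3%.

The window holds neither dissolution coefficient, so theta and epsilon left my figure unchanged. Under eta the same lines give 0.256 min⁻¹ and 0.194 M, then 0.431 M, 3.59 min and y = 81.8%, so I chose eta. For sat I carried no figure.

The forecast gave 55.5%, 16.5%, eta and 56%, saying “Doubling the substrate solubility speeds the productive step and shortens the side reaction's window”.

The flask gave 55.9%, 18.0%, eta with 25 percentage points, and 56.1%. Side product read 44.0% at 15.0 min and 44.0% at 30.0 min, with solid substrate at 0% at the earlier reading, which lies past the window of 7.61 min. With 4.00 equiv of reagent the charge is 1.12 M, so D becomes 3.75 M and the window shrinks to 1.71 min. That reckoning gives y = 87.8%, and that neighbouring flask stood at 86.2%.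

The rate constants come from no measurement; the result is computed.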